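**Retrosynthetic overview**
- The strategy rests on the C2=C3 bond of the pyrrole ring of the 1-methyl-2,3-disubstituted indole: C2 carries CH2–(1-methylindol-3-yl) and C3 carries the CH2 of the hydroxy-lactone chain. This bond is cut back to an amide C=O (→ C2) and an aryl ketone C=O (→ C3) held ortho on one benzene ring (14 ⇒ 13).
- Target 16 ⇒ 14 by acetonide removal and lactonisation; the syn acetonide ester 13 ⇒ trans hydroxy-lactone 11.
- 11 ⇒ boron aldol (chain C4–C5 bond) of keto amide 8 with aldehyde 4; the carbinol α to the carboxyl comes from D-malic acid 1, the second carbinol from reagent control.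
- 8 ⇒ aminoketone 6 + indolylacetic acid 5 (N-acylation); 4 ⇐ 1 through dioxolanones 2 and 3.
- Ring order: dioxolanone (step 1, temporary) → γ-lactone (step 5, temporary) → 1,3-dioxane acetonide (step 6) → pyrrole ring of the new indole (step 7) → γ-lactone of the target (step 8). The benzene rings and the first N-methylindole are bought.

Key step: step 7

Assumption: (−)-Ipc2BCl (Ipc = isopinocampheyl, from (+)-α-pinene) is taken as the antipode that sends a methyl-ketone enol borinate to the Re face of an unbranched aldehyde, which gives the (S) carbinol needed. If the sense is the opposite for this pair, (+)-Ipc2BCl is used in step 5 with nothing else changed.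

**Route**

Step 1
Reactants: 1 D-malic acid
Product: 2 2-[(4R)-2,2-dimethyl-5-oxo-1,3-dioxolan-4-yl]acetic acid
Conditions: 2,2-dimethoxypropane, TsOH·H2O (cat.), rt
Reagents that add atoms: 2,2-dimethoxypropane COC(C)(C)OC
Why: Acid-catalysed acetonide (dioxolanone) formation should take the α-hydroxy acid pair selectively into the five-membered ring and leave the β-carboxyl free, without touching the malate stereocentre.

Step 2
Reactants: 2 2-[(4R)-2,2-dimethyl-5-oxo-1,3-dioxolan-4-yl]acetic acid
Product: 3 (5R)-5-(2-hydroxyethyl)-2,2-dimethyl-1,3-dioxolan-4-one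
Conditions: BH3·SMe2, THF, 0 °C → rt; MeOH quench
Reagents that add atoms: none
Why: Chemoselective borane reduction of a free carboxylic acid (via the acyloxyborane) should be much faster than attack on the dioxolanone carbonyl, and no stereocentre is involved.

Step 3
Reactants: 3 (5R)-5-(2-hydroxyethyl)-2,2-dimethyl-1,3-dioxolan-4-one
Product: 4 2-[(4R)-2,2-dimethyl-5-oxo-1,3-dioxolan-4-yl]acetaldehyde
Conditions: Dess–Martin periodinane, NaHCO3, CH2Cl2, 0 °C → rt
Reagents that add atoms: none
Why: Buffered Dess–Martin oxidation should give the aldehyde without base, so that neither β-elimination of the ring oxygen nor epimerisation of the α-oxygenated centre is expected.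

Step 4
Reactants: 5 (1-methyl-1H-indol-3-yl)acetic acid; 6 1-[2-(methylamino)phenyl]ethanone
Product: 8 N-(2-acetylphenyl)-N-methyl-2-(1-methyl-1H-indol-3-yl)acetamide, via acid chloride 7 (not isolated)
Conditions: (COCl)2, DMF (cat.), CH2Cl2, 0 °C → rt; concentrate; then 6, pyridine, DMAP (cat.), CH2Cl2, 0 → 40 °C
Reagents that add atoms: none
Why: Acid chloride formation followed by N-acylation should overcome the low nucleophilicity of the hydrogen-bonded ortho-acyl N-methylaniline, and pyridine is too weak a base to start a Camps cyclisation.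

Step 5
Reactants: 8 N-(2-acetylphenyl)-N-methyl-2-(1-methyl-1H-indol-3-yl)acetamide; 4 2-[(4R)-2,2-dimethyl-5-oxo-1,3-dioxolan-4-yl]acetaldehyde
Product: 11 N-(2-{2-[(2S,4R)-4-hydroxy-5-oxooxolan-2-yl]acetyl}phenyl)-N-methyl-2-(1-methyl-1H-indol-3-yl)acetamide, via enol diisopinocampheylborinate 9 (not isolated), via dioxolanone aldol adduct 10 (not isolated)
Conditions: (−)-Ipc2BCl, Et3N, Et2O, 0 °C; then 4, −78 → −20 °C; pH 7 buffer/MeOH (no peroxide); then CSA (cat.), CH2Cl2, rt
Reagents that add atoms: none
Why: In this Paterson-type reagent-controlled boron aldol the chloroborane/Et3N pair should enolise only the methyl ketone (not the tertiary amide), the enol borinate should add to the aldehyde through a cyclic transition state in which the Ipc ligands select the Re face and so set the new carbinol as (S), and acid then lets this hydroxyl displace acetone from the dioxolanone (lactonisation) to give the trans lactone, from which the minor cis epimer can be removed.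

Step 6
Reactants: 11 N-(2-{2-[(2S,4R)-4-hydroxy-5-oxooxolan-2-yl]acetyl}phenyl)-N-methyl-2-(1-methyl-1H-indol-3-yl)acetamide
Product: 13 methyl (4R,6S)-2,2-dimethyl-6-(2-{2-[N-methyl-2-(1-methyl-1H-indol-3-yl)acetamido]phenyl}-2-oxoethyl)-1,3-dioxane-4-carboxylate, via dihydroxy methyl ester 12 (not isolated)
Conditions: CSA (cat.), MeOH/2,2-dimethoxypropane (1:5), rt → 40 °C; Et3N quench
Reagents that add atoms: methanol CO; 2,2-dimethoxypropane COC(C)(C)OC
Why: Acid-catalysed methanolysis of the α-hydroxy γ-lactone should be pulled forward by transketalisation of the freed syn-1,3-diol into the chair acetonide with both substituents equatorial (lactone opening with acetonide capture), with acyl–oxygen cleavage only, so that no stereocentre is touched.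

Step 7
Reactants: 13 methyl (4R,6S)-2,2-dimethyl-6-(2-{2-[N-methyl-2-(1-methyl-1H-indol-3-yl)acetamido]phenyl}-2-oxoethyl)-1,3-dioxane-4-carboxylate
Product: 14 methyl (4R,6R)-2,2-dimethyl-6-({1-methyl-2-[(1-methyl-1H-indol-3-yl)methyl]-1H-indol-3-yl}methyl)-1,3-dioxane-4-carboxylate
Conditions: TiCl3, Zn dust, DME, reflux; Celite, aq. K2CO3 work-up
Reagents that add atoms: none
Why: Zinc-reduced titanium should transfer an electron to the titanium-bound aryl ketone, the ketyl (or titanaoxirane) carbon should add to the neighbouring amide carbonyl, and the titanium diolate should lose both oxygens to give the C2=C3 double bond, so that the ketone carbon becomes C3 and the amide carbon C2. This is the McMurry-type oxo-amide coupling of ortho-acyl anilides (Fürstner indole synthesis), which accepts aryl alkyl ketones, tertiary N-alkyl amides, esters and acetals. The pyrrole ring closes by C–C bond formation between the two carbonyl carbons, formally a 5-exo-trig attack of the ketyl carbon on the amide C=O, with N1, C7a and C3a already in place. No stereocentre is formed, and the two dioxane stereocentres should be untouched because the medium is not basic; the descriptor at C6 changes from S to R only through the change in substituent priority. The step needs ketone–amide coupling to be faster than ketone–ester coupling, intermolecular pinacol coupling and loss of the β-oxygen: the ortho template makes the five-membered closure the fastest event, the cis-diequatorial acetonide holds the ester away from the ketyl carbon, and the β-oxygen is a ring acetal oxygen, a poor leaving group without base.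

Step 8
Reactants: 14 methyl (4R,6R)-2,2-dimethyl-6-({1-methyl-2-[(1-methyl-1H-indol-3-yl)methyl]-1H-indol-3-yl}methyl)-1,3-dioxane-4-carboxylate
Product: 16 chaetoindolone C (3R,5R)-3-hydroxy-5-({1-methyl-2-[(1-methyl-1H-indol-3-yl)methyl]-1H-indol-3-yl}methyl)oxolan-2-one, via dihydroxy methyl ester 15 (not isolated)
Conditions: TsOH·H2O (cat.), THF/H2O (4:1), 40 °C
Reagents that add atoms: none
Why: Dilute aqueous acid should hydrolyse the acetonide and the freed 4-hydroxyl should close onto the methyl ester (acid-catalysed lactonisation, 5-exo-trig), with both carbinol centres retained because no C–O bond at a stereocentre is broken.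

**Compound list**

1 | D-malic acid, (R)-2-hydroxybutanedioic acid | OC(=O)C[C@H](C(=O)O)O | starting material
2 | 2-[(4R)-2,2-dimethyl-5-oxo-1,3-dioxolan-4-yl]acetic acid | OC(=O)C[C@@H]1C(=O)OC(C)(C)O1 | intermediate
3 | (5R)-5-(2-hydroxyethyl)-2,2-dimethyl-1,3-dioxolan-4-one | OCC[C@@H]1C(=O)OC(C)(C)O1 | intermediate
4 | 2-[(4R)-2,2-dimethyl-5-oxo-1,3-dioxolan-4-yl]acetaldehyde | O=CC[C@@H]1C(=O)OC(C)(C)O1 | intermediate
5 | (1-methyl-1H-indol-3-yl)acetic acid | Cn1cc(CC(=O)O)c2ccccc21 | starting material
6 | 1-[2-(methylamino)phenyl]ethanone | CNc1ccccc1C(C)=O | starting material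
7 | (1-methyl-1H-indol-3-yl)acetyl chloride | Cn1cc(CC(=O)Cl)c2ccccc21 | intermediate (not isolated)
8 | N-(2-acetylphenyl)-N-methyl-2-(1-methyl-1H-indol-3-yl)acetamide | CC(=O)c1ccccc1N(C)C(=O)Cc1cn(C)c2ccccc12 | intermediate
9 | enol diisopinocampheylborinate of 8, N-(2-{1-[(diisopinocampheylboranyl)oxy]ethenyl}phenyl)-N-methyl-2-(1-methyl-1H-indol-3-yl)acetamide | C=C(OB([C@@H]1C[C@@H]2C[C@H]([C@H]1C)C2(C)C)[C@@H]1C[C@@H]2C[C@H]([C@H]1C)C2(C)C)c1ccccc1N(C)C(=O)Cc1cn(C)c2ccccc12 | intermediate (not isolated)
10 | N-(2-{(3S)-4-[(4R)-2,2-dimethyl-5-oxo-1,3-dioxolan-4-yl]-3-hydroxybutanoyl}phenyl)-N-methyl-2-(1-methyl-1H-indol-3-yl)acetamide | CC1(C)O[C@H](C[C@H](O)CC(=O)c2ccccc2N(C)C(=O)Cc2cn(C)c3ccccc23)C(=O)O1 | intermediate (not isolated)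
11 | N-(2-{2-[(2S,4R)-4-hydroxy-5-oxooxolan-2-yl]acetyl}phenyl)-N-methyl-2-(1-methyl-1H-indol-3-yl)acetamide (trans lactone) | Cn1cc(CC(=O)N(C)c2ccccc2C(=O)C[C@@H]2C[C@@H](O)C(=O)O2)c2ccccc21 | intermediate
12 | methyl (2R,4S)-2,4-dihydroxy-6-{2-[N-methyl-2-(1-methyl-1H-indol-3-yl)acetamido]phenyl}-6-oxohexanoate | COC(=O)[C@H](O)C[C@H](O)CC(=O)c1ccccc1N(C)C(=O)Cc1cn(C)c2ccccc12 | intermediate (not isolated)
13 | methyl (4R,6S)-2,2-dimethyl-6-(2-{2-[N-methyl-2-(1-methyl-1H-indol-3-yl)acetamido]phenyl}-2-oxoethyl)-1,3-dioxane-4-carboxylate (syn acetonide) | COC(=O)[C@H]1C[C@@H](CC(=O)c2ccccc2N(C)C(=O)Cc2cn(C)c3ccccc23)OC(C)(C)O1 | intermediate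
14 | methyl (4R,6R)-2,2-dimethyl-6-({1-methyl-2-[(1-methyl-1H-indol-3-yl)methyl]-1H-indol-3-yl}methyl)-1,3-dioxane-4-carboxylate (syn acetonide) | COC(=O)[C@H]1C[C@@H](Cc2c3ccccc3n(C)c2Cc2cn(C)c3ccccc23)OC(C)(C)O1 | intermediate
15 | methyl (2R,4R)-2,4-dihydroxy-5-{1-methyl-2-[(1-methyl-1H-indol-3-yl)methyl]-1H-indol-3-yl}pentanoate | COC(=O)[C@H](O)C[C@H](O)Cc1c2ccccc2n(C)c1Cc1cn(C)c2ccccc12 | intermediate (not isolated)
16 | chaetoindolone C, (3R,5R)-3-hydroxy-5-({1-methyl-2-[(1-methyl-1H-indol-3-yl)methyl]-1H-indol-3-yl}methyl)oxolan-2-one | Cn1cc(Cc2c(C[C@@H]3C[C@@H](O)C(=O)O3)c3ccccc3n2C)c2ccccc21 | target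

**Step count**
Total: 8 steps. Longest linear sequence: 7 steps (steps 1, 2, 3, 5, 6, 7, 8 from D-malic acid).

**Steps most likely to fail**

1. Step 7 (key step). What may go wrong: the hot, Lewis-acidic titanium/zinc chloride medium may strip the acetonide or trigger elimination of the β-oxygen across the CH2 next to the ketone, or the ketyl may be reduced further or dimerise before it reaches the hindered tertiary amide. Fallback, setting out from 11 and returning at 16: the coupling is moved onto the lactone, so that neither an acetonide nor an open-chain ester enters it and steps 6 and 8 fall away. The 3-hydroxyl of 11 is silylated (TBSCl, imidazole, DMF) to N-(2-{2-[(2S,4R)-4-(tert-butyldimethylsilyloxy)-5-oxooxolan-2-yl]acetyl}phenyl)-N-methyl-2-(1-methyl-1H-indol-3-yl)acetamide F1. F1 is cyclised with preformed titanium–graphite (TiCl3, C8K, DME, reflux; no zinc chloride in the medium) to (3R,5R)-3-(tert-butyldimethylsilyloxy)-5-({1-methyl-2-[(1-methyl-1H-indol-3-yl)methyl]-1H-indol-3-yl}methyl)oxolan-2-one F2. HF·pyridine in THF then removes the silyl group to give 16.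

2. Step 5. What may go wrong: poor facial selectivity of the enol borinate on the aldehyde (the inherent selectivity of Ipc-controlled methyl-ketone aldols is only moderate and the β-oxygen of the aldehyde gives no helpful bias), or binding of the boron reagent by the amide. Fallback, setting out from 11 of low diastereomeric purity and returning at 13: the carbinol centre is erased and reset under thermodynamic control from the malate centre. DBU and MeI in MeCN open both epimers by E1cB elimination of the lactone carboxylate and esterify it in situ, giving the single enone methyl (2R,4E)-2-hydroxy-6-{2-[N-methyl-2-(1-methyl-1H-indol-3-yl)acetamido]phenyl}-6-oxohex-4-enoate F3. Benzaldehyde with catalytic KOt-Bu (THF, 0 °C) adds the C2 alkoxide as its hemiacetal to the enone (oxa-Michael) to give the all-cis benzylidene acetal methyl (2R,4R,6S)-6-(2-{2-[N-methyl-2-(1-methyl-1H-indol-3-yl)acetamido]phenyl}-2-oxoethyl)-2-phenyl-1,3-dioxane-4-carboxylate F4. Acetal exchange under the conditions of step 6 (CSA, MeOH, excess 2,2-dimethoxypropane) then gives 13.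

3. Step 6. What may go wrong: the γ-lactone may resist acid methanolysis and remain the thermodynamic sink, or the freed 2-hydroxyl may close onto the aryl ketone as a cyclic ketal, or acid-promoted elimination next to the ketone may compete. Fallback, setting out from 10 (step 5 worked up without the acid treatment) and returning at 13: the lactone is never formed. The carbinol of 10 is silylated (TESOTf, 2,6-lutidine, CH2Cl2, −78 °C) to N-(2-{(3S)-4-[(4R)-2,2-dimethyl-5-oxo-1,3-dioxolan-4-yl]-3-(triethylsilyloxy)butanoyl}phenyl)-N-methyl-2-(1-methyl-1H-indol-3-yl)acetamide F5. The dioxolanone is opened with K2CO3 in MeOH at 0 °C to methyl (2R,4S)-2-hydroxy-6-{2-[N-methyl-2-(1-methyl-1H-indol-3-yl)acetamido]phenyl}-6-oxo-4-(triethylsilyloxy)hexanoate F6. PPTS with 2,2-dimethoxypropane in acetone/MeOH then forms the mixed ketal at the 2-hydroxyl, cleaves the silyl ether and closes the acetonide to give 13.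

**Further compounds**

F1 | step 7 | N-(2-{2-[(2S,4R)-4-(tert-butyldimethylsilyloxy)-5-oxooxolan-2-yl]acetyl}phenyl)-N-methyl-2-(1-methyl-1H-indol-3-yl)acetamide | Cn1cc(CC(=O)N(C)c2ccccc2C(=O)C[C@@H]2C[C@@H](O[Si](C)(C)C(C)(C)C)C(=O)O2)c2ccccc21
F2 | step 7 | (3R,5R)-3-(tert-butyldimethylsilyloxy)-5-({1-methyl-2-[(1-methyl-1H-indol-3-yl)methyl]-1H-indol-3-yl}methyl)oxolan-2-one | Cn1cc(Cc2c(C[C@@H]3C[C@@H](O[Si](C)(C)C(C)(C)C)C(=O)O3)c3ccccc3n2C)c2ccccc21
F3 | step 5 | methyl (2R,4E)-2-hydroxy-6-{2-[N-methyl-2-(1-methyl-1H-indol-3-yl)acetamido]phenyl}-6-oxohex-4-enoate | COC(=O)[C@H](O)C/C=C/C(=O)c1ccccc1N(C)C(=O)Cc1cn(C)c2ccccc12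
F4 | step 5 | methyl (2R,4R,6S)-6-(2-{2-[N-methyl-2-(1-methyl-1H-indol-3-yl)acetamido]phenyl}-2-oxoethyl)-2-phenyl-1,3-dioxane-4-carboxylate | COC(=O)[C@H]1C[C@@H](CC(=O)c2ccccc2N(C)C(=O)Cc2cn(C)c3ccccc23)O[C@@H](c2ccccc2)O1
F5 | step 6 | N-(2-{(3S)-4-[(4R)-2,2-dimethyl-5-oxo-1,3-dioxolan-4-yl]-3-(triethylsilyloxy)butanoyl}phenyl)-N-methyl-2-(1-methyl-1H-indol-3-yl)acetamide | CC[Si](CC)(CC)O[C@@H](C[C@H]1OC(C)(C)OC1=O)CC(=O)c1ccccc1N(C)C(=O)Cc1cn(C)c2ccccc12
F6 | step 6 | methyl (2R,4S)-2-hydroxy-6-{2-[N-methyl-2-(1-methyl-1H-indol-3-yl)acetamido]phenyl}-6-oxo-4-(triethylsilyloxy)hexanoate | COC(=O)[C@H](O)C[C@H](O[Si](CC)(CC)CC)CC(=O)c1ccccc1N(C)C(=O)Cc1cn(C)c2ccccc12
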